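**Strategy.** Ring A is cut between C1–C2 and C4–C5 (labdane numbering), so that its C2–C3–C4(CH3)2 edge arrives as one five-carbon reagent. The key step exploits the fact that C1, C10 and C5 can be stored as a cyclopropane fused to ring B and conjugated to a temporary C6 ketone. An isopentenyl cuprate opens this ring at C1 (C1–C2). In the same flask, acid turns the pendant isopropenyl group into the C4 cation, which the C6 enol captures at C5 (C4–C5). The precursor is a bicyclo[4.1.0]heptan-2-one carrying the angular methyl, the citronellol-derived side chain and the C17 ester; the ketone also lets C5 settle trans.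

Key step: step 8

Remarks on the chemistry (assumptions):
- Labdane numbering is used for atom labels throughout.
- C8 (the ester-bearing ring carbon) is carried as a mixture of epimers, drawn without a descriptor, until it becomes sp2 in step 11.
- The facial sense of (R)-BINAP in step 3 is assumed to follow that of acyclic (E)-acceptors.
- The lithium dialkylcuprate of step 8 is prepared beforehand from commercial 4-bromo-2-methylbut-1-ene (tBuLi, then CuI, Et2O).

**Route**

Step 1
Reactants: 1 (S)-citronellol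
Product: 2 (S)-citronellyl pivalate
Conditions: PivCl, pyridine, DMAP (cat.), CH2Cl2, 0 → 23 °C
Reagents that add atoms: pivaloyl chloride, CC(C)(C)C(=O)Cl
Why: Acylation of the primary alcohol (nucleophilic acyl substitution) installs a pivalate that should tolerate the amide base, the acids and the cuprate used later and is removed together with the ester reduction in step 12; no stereocentre is touched.

Step 2
Reactants: 2 (S)-citronellyl pivalate; 3 methyl acrylate
Product: 4 methyl (2E,6S)-8-[(2,2-dimethylpropanoyl)oxy]-6-methyloct-2-enoate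
Conditions: 3 (5 equiv), second-generation Hoveyda–Grubbs catalyst (5 mol%), CH2Cl2, 40 °C
Reagents that add atoms: none
Why: Olefin cross-metathesis between the 2-methylprop-1-enyl terminus and the electron-poor acrylate releases volatile 2-methylpropene and should give the (E)-enoate under thermodynamic control; the C13 stereocentre from citronellol is remote and untouched.

Step 3
Reactants: 4 methyl (2E,6S)-8-[(2,2-dimethylpropanoyl)oxy]-6-methyloct-2-enoate; 5 isopropenylboronic acid pinacol ester
Product: 6 methyl (3S,6S)-8-[(2,2-dimethylpropanoyl)oxy]-6-methyl-3-(prop-1-en-2-yl)octanoate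
Conditions: [Rh(OH)(cod)]2 (2.5 mol%), (R)-BINAP (6 mol%), 1,4-dioxane/H2O (10:1), 50 °C
Reagents that add atoms: none
Why: Rhodium-catalysed asymmetric 1,4-addition of the alkenylboronate (Hayashi–Miyaura reaction) sets C9, since the (R)-BINAP–rhodium alkenyl species should insert the (E)-enoate on the face that gives the (3S) product, independent of the remote C13 centre.

Step 4
Reactants: 6 methyl (3S,6S)-8-[(2,2-dimethylpropanoyl)oxy]-6-methyl-3-(prop-1-en-2-yl)octanoate; 7 allyl bromoacetate
Product: 8 1-methyl 4-(prop-2-en-1-yl) 2-[(3S,6S)-8-[(2,2-dimethylpropanoyl)oxy]-2,6-dimethyloct-1-en-3-yl]butanedioate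
Conditions: LiN(iPr)2, THF, −78 °C; then 7, −78 → −20 °C
Reagents that add atoms: none
Why: Alkylation of the lithium ester enolate (SN2 on the alpha-bromo ester) adds C7 and C6; the new centre C8 forms as a mixture that is inconsequential because C8 becomes sp2 in step 11.

Step 5
Reactants: 8 1-methyl 4-(prop-2-en-1-yl) 2-[(3S,6S)-8-[(2,2-dimethylpropanoyl)oxy]-2,6-dimethyloct-1-en-3-yl]butanedioate
Product: 9 (4S,7S)-9-[(2,2-dimethylpropanoyl)oxy]-3-(methoxycarbonyl)-7-methyl-4-(prop-1-en-2-yl)nonanoic acid
Conditions: Pd(PPh3)4 (3 mol%), morpholine, THF, 23 °C; dilute citric acid work-up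
Reagents that add atoms: none
Why: Tsuji–Trost deallylation, in which zerovalent palladium ionises the allyl ester to a pi-allyl complex that morpholine captures, should free the C6 acid under neutral conditions that spare the acid-sensitive isopropenyl group, the methyl ester and the pivalate.

Step 6
Reactants: 9 (4S,7S)-9-[(2,2-dimethylpropanoyl)oxy]-3-(methoxycarbonyl)-7-methyl-4-(prop-1-en-2-yl)nonanoic acid
Product: 12 methyl (2S)-2-[(3S)-5-[(2,2-dimethylpropanoyl)oxy]-3-methylpentyl]-3-methyl-5-oxocyclohex-3-ene-1-carboxylate, via acid chloride 10 (not isolated), via chloro ketone 11 (not isolated)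
Conditions: 1-chloro-N,N,2-trimethylprop-1-en-1-amine, CH2Cl2, 0 °C; then SnCl4 (0.3 equiv), −78 °C; then Et3N, −78 → 0 °C
Reagents that add atoms: none
Why: Intramolecular Friedel–Crafts-type acylation of the 1,1-disubstituted alkene (Darzens–Nenitzescu reaction) should close ring B by Markovnikov attack of the terminal CH2 (C5) on the acylium ion, after which chloride capture at C10 and amine-induced E1cB loss of HCl give the conjugated enone without conditions that would enolise C9.

Step 7
Reactants: 12 methyl (2S)-2-[(3S)-5-[(2,2-dimethylpropanoyl)oxy]-3-methylpentyl]-3-methyl-5-oxocyclohex-3-ene-1-carboxylate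
Product: 13 methyl (1R,2S,6R)-2-[(3S)-5-[(2,2-dimethylpropanoyl)oxy]-3-methylpentyl]-1-methyl-5-oxobicyclo[4.1.0]heptane-3-carboxylate
Conditions: Me3S(O)I, NaH, DMSO, 23 → 50 °C
Reagents that add atoms: trimethylsulfoxonium iodide, C[S+](C)(C)=O.[I-]
Why: In this Corey–Chaykovsky cyclopropanation (Michael-initiated ring closure) the sulfoxonium ylide should add to the beta carbon C10 anti to the adjacent C9 side chain and the enolate then displaces dimethyl sulfoxide, so the new CH2 (C1) is trans and the C10 methyl cis to the side chain, with C5 fixed by the obligatory cis ring fusion.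

Step 8
Reactants: 13 methyl (1R,2S,6R)-2-[(3S)-5-[(2,2-dimethylpropanoyl)oxy]-3-methylpentyl]-1-methyl-5-oxobicyclo[4.1.0]heptane-3-carboxylate
Product: 16 methyl (1S,4aS,8aR)-1-[(3S)-5-[(2,2-dimethylpropanoyl)oxy]-3-methylpentyl]-5,5,8a-trimethyl-4-oxodecahydronaphthalene-2-carboxylate, via lithium enolate 14 (not isolated), via seco-ketone 15 (not isolated)
Conditions: LiCu(CH2CH2C(CH3)=CH2)2 (2.5 equiv), Et2O, −20 → 23 °C; then Et2O replaced by CH2Cl2, CF3SO3H (5 equiv), 0 → 23 °C
Reagents that add atoms: lithium bis(3-methylbut-3-en-1-yl)cuprate, [Li+].C=C(C)CC[Cu-]CCC(C)=C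
Why: The Gilman cuprate should attack the unsubstituted cyclopropane carbon C1 in an SN2-like homoconjugate (1,5-) addition, breaking the C1–C5 bond that is aligned with the carbonyl pi system and releasing the C5=C6 lithium enolate 14 (C1–C2 formed); after the solvent change, CF3SO3H protonates the enolate to seco-ketone 15 and the isopropenyl group to the tertiary C4 cation, which the C5 enol carbon captures (C4–C5 formed). The closest known reactions are the ring opening of bicyclo[4.1.0]heptan-2-ones by lithium dialkylcuprates and the acid-mediated intramolecular alpha-tert-alkylation of ketones (cation–enol cyclization, as in polyene cyclizations terminated by enol derivatives). Ring A closes in a 6-exo mode with respect to the enol double bond by Markovnikov attack on the C4 cation, the alternative closures from the C7 enol or from oxygen requiring eight-membered rings. The new stereocentre C5 is alpha to the C6 ketone and is set under thermodynamic control: the kinetically expected cis-fused ketone should epimerise through the enol in the acid medium to the trans-decalone with H-5 anti to the C10 methyl. The step needs regioselective cleavage of the cyclopropane, which is secured because the quaternary C10 cannot be attacked and a cuprate, unlike a Lewis acid, cannot ionise the C5–C10 bond; it also needs chemoselectivity over the two esters, which Gilman reagents and CF3SO3H should leave intact.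

Step 9
Reactants: 16 methyl (1S,4aS,8aR)-1-[(3S)-5-[(2,2-dimethylpropanoyl)oxy]-3-methylpentyl]-5,5,8a-trimethyl-4-oxodecahydronaphthalene-2-carboxylate
Product: 17 methyl (1S,4aS,8aR)-1-[(3S)-5-[(2,2-dimethylpropanoyl)oxy]-3-methylpentyl]-5,5,8a-trimethyl-4-[(trifluoromethanesulfonyl)oxy]-1,2,4a,5,6,7,8,8a-octahydronaphthalene-2-carboxylate
Conditions: KN(SiMe3)2, THF, −78 °C; then PhN(SO2CF3)2, −78 → 0 °C
Reagents that add atoms: N-phenylbis(trifluoromethanesulfonimide), O=S(=O)(C(F)(F)F)N(c1ccccc1)S(=O)(=O)C(F)(F)F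
Why: Kinetic deprotonation at C7, the only unhindered alpha position (H-5 lies between two quaternary carbons), and O-sulfonylation of the enolate should give the C6 enol triflate regioselectively.

Step 10
Reactants: 17 methyl (1S,4aS,8aR)-1-[(3S)-5-[(2,2-dimethylpropanoyl)oxy]-3-methylpentyl]-5,5,8a-trimethyl-4-[(trifluoromethanesulfonyl)oxy]-1,2,4a,5,6,7,8,8a-octahydronaphthalene-2-carboxylate
Product: 18 methyl (1S,4aS,8aR)-1-[(3S)-5-[(2,2-dimethylpropanoyl)oxy]-3-methylpentyl]-5,5,8a-trimethyl-1,2,4a,5,6,7,8,8a-octahydronaphthalene-2-carboxylate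
Conditions: Pd(OAc)2 (5 mol%), PPh3 (10 mol%), nBu3N, HCO2H, DMF, 60 °C
Reagents that add atoms: none
Why: Palladium-catalysed reduction of the enol triflate with formate (oxidative addition to zerovalent palladium, formate exchange, decarboxylation, reductive elimination) should remove the C6 oxygen and leave the 6,7-alkene.

Step 11
Reactants: 18 methyl (1S,4aS,8aR)-1-[(3S)-5-[(2,2-dimethylpropanoyl)oxy]-3-methylpentyl]-5,5,8a-trimethyl-1,2,4a,5,6,7,8,8a-octahydronaphthalene-2-carboxylate
Product: 19 methyl (1R,4aS,8aS)-1-[(3S)-5-[(2,2-dimethylpropanoyl)oxy]-3-methylpentyl]-5,5,8a-trimethyl-1,4,4a,5,6,7,8,8a-octahydronaphthalene-2-carboxylate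
Conditions: DBU, toluene, 80 °C
Reagents that add atoms: none
Why: Base-mediated isomerisation of the beta,gamma-unsaturated ester through its dienolate (protonation at C6) should move the alkene into conjugation, delivering the trisubstituted 7,8-alkene and erasing the C8 centre under thermodynamic control.

Step 12
Reactants: 19 methyl (1R,4aS,8aS)-1-[(3S)-5-[(2,2-dimethylpropanoyl)oxy]-3-methylpentyl]-5,5,8a-trimethyl-1,4,4a,5,6,7,8,8a-octahydronaphthalene-2-carboxylate
Product: 20 (3S)-5-[(1R,4aS,8aS)-2-(hydroxymethyl)-5,5,8a-trimethyl-1,4,4a,5,6,7,8,8a-octahydronaphthalen-1-yl]-3-methylpentan-1-ol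
Conditions: iBu2AlH (6 equiv), CH2Cl2, −78 → 0 °C; aqueous potassium sodium tartrate work-up
Reagents that add atoms: none
Why: Hydride reduction with iBu2AlH should convert the conjugated methyl ester into the C17 allylic alcohol (1,2-reduction) and cleave the pivalate to the C15 alcohol in the same operation.

Step 13
Reactants: 20 (3S)-5-[(1R,4aS,8aS)-2-(hydroxymethyl)-5,5,8a-trimethyl-1,4,4a,5,6,7,8,8a-octahydronaphthalen-1-yl]-3-methylpentan-1-ol
Product: 21 (5S,9R,10S,13S)-labd-7-ene-15,17-diyl diacetate (CNP0294037.1)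
Conditions: Ac2O, pyridine, DMAP (cat.), CH2Cl2, 23 °C
Reagents that add atoms: acetic anhydride, CC(=O)OC(C)=O
Why: DMAP-catalysed acylation of both primary alcohols should give the diacetate without touching any stereocentre.

**Compound list**

1 | (S)-citronellol, (3S)-3,7-dimethyloct-6-en-1-ol | OCC[C@@H](C)CCC=C(C)C | starting material
2 | (S)-citronellyl pivalate, (3S)-3,7-dimethyloct-6-en-1-yl 2,2-dimethylpropanoate | CC(C)(C)C(=O)OCC[C@@H](C)CCC=C(C)C | intermediate
3 | methyl acrylate | C=CC(=O)OC | starting material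
4 | methyl (2E,6S)-8-[(2,2-dimethylpropanoyl)oxy]-6-methyloct-2-enoate | CC(C)(C)C(=O)OCC[C@@H](C)CC/C=C/C(=O)OC | intermediate
5 | isopropenylboronic acid pinacol ester, 4,4,5,5-tetramethyl-2-(prop-1-en-2-yl)-1,3,2-dioxaborolane | CC(=C)B1OC(C)(C)C(C)(C)O1 | starting material
6 | methyl (3S,6S)-8-[(2,2-dimethylpropanoyl)oxy]-6-methyl-3-(prop-1-en-2-yl)octanoate | CC(C)(C)C(=O)OCC[C@@H](C)CC[C@H](C(C)=C)CC(=O)OC | intermediate
7 | allyl bromoacetate, prop-2-en-1-yl bromoacetate | C=CCOC(=O)CBr | starting material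
8 | 1-methyl 4-(prop-2-en-1-yl) 2-[(3S,6S)-8-[(2,2-dimethylpropanoyl)oxy]-2,6-dimethyloct-1-en-3-yl]butanedioate (both epimers at C-2 of the butanedioate, i.e. C8) | CC(C)(C)C(=O)OCC[C@@H](C)CC[C@H](C(C)=C)C(CC(=O)OCC=C)C(=O)OC | intermediate
9 | (4S,7S)-9-[(2,2-dimethylpropanoyl)oxy]-3-(methoxycarbonyl)-7-methyl-4-(prop-1-en-2-yl)nonanoic acid (epimers at C-3) | CC(C)(C)C(=O)OCC[C@@H](C)CC[C@H](C(C)=C)C(CC(=O)O)C(=O)OC | intermediate
10 | acid chloride of 9, methyl (3S,6S)-2-(2-chloro-2-oxoethyl)-8-[(2,2-dimethylpropanoyl)oxy]-6-methyl-3-(prop-1-en-2-yl)octanoate | CC(C)(C)C(=O)OCC[C@@H](C)CC[C@H](C(C)=C)C(CC(=O)Cl)C(=O)OC | intermediate (not isolated)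
11 | chloro ketone, methyl (2S)-3-chloro-2-[(3S)-5-[(2,2-dimethylpropanoyl)oxy]-3-methylpentyl]-3-methyl-5-oxocyclohexane-1-carboxylate (mixture at C-1 and C-3) | CC(C)(C)C(=O)OCC[C@@H](C)CC[C@H]1C(C(=O)OC)CC(=O)CC1(C)Cl | intermediate (not isolated)
12 | methyl (2S)-2-[(3S)-5-[(2,2-dimethylpropanoyl)oxy]-3-methylpentyl]-3-methyl-5-oxocyclohex-3-ene-1-carboxylate (epimers at C-1) | CC(C)(C)C(=O)OCC[C@@H](C)CC[C@H]1C(C(=O)OC)CC(=O)C=C1C | intermediate
13 | methyl (1R,2S,6R)-2-[(3S)-5-[(2,2-dimethylpropanoyl)oxy]-3-methylpentyl]-1-methyl-5-oxobicyclo[4.1.0]heptane-3-carboxylate (cyclopropane CH2 anti to the side chain; epimers at C-3) | CC(C)(C)C(=O)OCC[C@@H](C)CC[C@H]1C(C(=O)OC)CC(=O)[C@@H]2C[C@]12C | intermediate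
14 | lithium enolate of 15 (C5=C6 enolate formed on ring opening) | CC(C)(C)C(=O)OCC[C@@H](C)CC[C@H]1C(C(=O)OC)CC(O[Li])=C[C@]1(C)CCCC(C)=C | intermediate (not isolated)
15 | seco-ketone, methyl (2S,3S)-2-[(3S)-5-[(2,2-dimethylpropanoyl)oxy]-3-methylpentyl]-3-methyl-3-(4-methylpent-4-en-1-yl)-5-oxocyclohexane-1-carboxylate (epimers at C-1) | CC(C)(C)C(=O)OCC[C@@H](C)CC[C@H]1C(C(=O)OC)CC(=O)C[C@]1(C)CCCC(C)=C | intermediate (not isolated)
16 | methyl (1S,4aS,8aR)-1-[(3S)-5-[(2,2-dimethylpropanoyl)oxy]-3-methylpentyl]-5,5,8a-trimethyl-4-oxodecahydronaphthalene-2-carboxylate (trans ring fusion; epimers at C-2) | CC(C)(C)C(=O)OCC[C@@H](C)CC[C@H]1C(C(=O)OC)CC(=O)[C@H]2C(C)(C)CCC[C@]12C | intermediate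
17 | methyl (1S,4aS,8aR)-1-[(3S)-5-[(2,2-dimethylpropanoyl)oxy]-3-methylpentyl]-5,5,8a-trimethyl-4-[(trifluoromethanesulfonyl)oxy]-1,2,4a,5,6,7,8,8a-octahydronaphthalene-2-carboxylate | CC(C)(C)C(=O)OCC[C@@H](C)CC[C@H]1C(C(=O)OC)C=C(OS(=O)(=O)C(F)(F)F)[C@H]2C(C)(C)CCC[C@]12C | intermediate
18 | methyl (1S,4aS,8aR)-1-[(3S)-5-[(2,2-dimethylpropanoyl)oxy]-3-methylpentyl]-5,5,8a-trimethyl-1,2,4a,5,6,7,8,8a-octahydronaphthalene-2-carboxylate | CC(C)(C)C(=O)OCC[C@@H](C)CC[C@H]1C(C(=O)OC)C=C[C@H]2C(C)(C)CCC[C@]12C | intermediate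
19 | methyl (1R,4aS,8aS)-1-[(3S)-5-[(2,2-dimethylpropanoyl)oxy]-3-methylpentyl]-5,5,8a-trimethyl-1,4,4a,5,6,7,8,8a-octahydronaphthalene-2-carboxylate | CC(C)(C)C(=O)OCC[C@@H](C)CC[C@H]1C(C(=O)OC)=CC[C@H]2C(C)(C)CCC[C@]12C | intermediate
20 | (3S)-5-[(1R,4aS,8aS)-2-(hydroxymethyl)-5,5,8a-trimethyl-1,4,4a,5,6,7,8,8a-octahydronaphthalen-1-yl]-3-methylpentan-1-ol | OCC[C@@H](C)CC[C@H]1C(CO)=CC[C@H]2C(C)(C)CCC[C@]12C | intermediate
21 | (5S,9R,10S,13S)-labd-7-ene-15,17-diyl diacetate, [(1R,4aS,8aS)-1-[(3S)-5-(acetyloxy)-3-methylpentyl]-5,5,8a-trimethyl-1,4,4a,5,6,7,8,8a-octahydronaphthalen-2-yl]methyl acetate | CC(=O)OCC[C@@H](C)CC[C@H]1C(COC(C)=O)=CC[C@H]2C(C)(C)CCC[C@]12C | target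

**Step count and risks**

Total step count: 13. Longest linear sequence: 13 steps from (S)-citronellol (1); the cuprate of step 8 is a separately prepared reagent.

Steps most likely to fail:

1. Step 8 (key step). The cuprate may open the hindered cyclopropane too slowly, because C1 neighbours the quaternary C10, so that enolisation or carbonyl addition competes. The C4 cation may also lose a proton faster than the enol captures it, or C5 may not fully equilibrate to the trans fusion. The fallback makes the two bonds in two operations with known chemistry and sets out from 13. Me3SiI (CH2Cl2, −78 °C, then aqueous work-up) should open the cyclopropane at C1 to the gamma-iodo ketone methyl (2S,3S)-2-[(3S)-5-[(2,2-dimethylpropanoyl)oxy]-3-methylpentyl]-3-(iodomethyl)-3-methyl-5-oxocyclohexane-1-carboxylate F1. A nickel-catalysed Negishi alkyl–alkyl coupling (Ni(cod)2, s-Bu-Pybox, DMA) of F1 with (3-methylbut-3-en-1-yl)zinc bromide (from 4-bromo-2-methylbut-1-ene and zinc) proceeds by radical oxidative addition and so should tolerate the neopentyl-type iodide. It gives seco-ketone 15, where the fallback rejoins the route; 15 is then cyclised with CF3SO3H as in step 8 to give 16.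

2. Step 3. Protodeboronation of the alpha-branched alkenylboronate may outrun insertion into the beta-alkyl enoate, or facial discrimination may be insufficient. The fallback replaces catalyst control by an oxazolidinone auxiliary and sets out from 2. Cross-metathesis of 2 with (4R)-4-phenyl-3-(prop-2-enoyl)-1,3-oxazolidin-2-one F2 (from the commercial oxazolidinone and acryloyl chloride) should give the N-enoyl imide (4R)-3-[(2E,6S)-8-[(2,2-dimethylpropanoyl)oxy]-6-methyloct-2-enoyl]-4-phenyl-1,3-oxazolidin-2-one F3. Isopropenylmagnesium bromide with CuBr·SMe2 (THF, −40 °C) should add to the chelated imide anti to the phenyl group to give (4R)-3-[(3S,6S)-8-[(2,2-dimethylpropanoyl)oxy]-6-methyl-3-(prop-1-en-2-yl)octanoyl]-4-phenyl-1,3-oxazolidin-2-one F4. MeOMgBr in methanol then cleaves the auxiliary and returns to 6.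

3. Step 7. The basic ylide may deprotonate the gamma position (C9) of the enone and erode its configuration, or may attack the beta,beta-disubstituted carbon with poor conversion or facial control. The fallback uses a neutral cycloaddition–extrusion sequence and sets out from 12. 1,3-Dipolar cycloaddition of diazomethane (Et2O, 0 → 23 °C) across C5=C10, anti to the side chain, should give the 1-pyrazoline F5 (CH2 on C10, nitrogen on C5). Photolysis (350 nm, benzene) extrudes nitrogen and returns to 13.

Further compounds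
F1 | step 8 | methyl (2S,3S)-2-[(3S)-5-[(2,2-dimethylpropanoyl)oxy]-3-methylpentyl]-3-(iodomethyl)-3-methyl-5-oxocyclohexane-1-carboxylate | CC(C)(C)C(=O)OCC[C@@H](C)CC[C@H]1C(C(=O)OC)CC(=O)C[C@]1(C)CI
F2 | step 3 | (4R)-4-phenyl-3-(prop-2-enoyl)-1,3-oxazolidin-2-one | C=CC(=O)N1[C@H](c2ccccc2)COC1=O
F3 | step 3 | (4R)-3-[(2E,6S)-8-[(2,2-dimethylpropanoyl)oxy]-6-methyloct-2-enoyl]-4-phenyl-1,3-oxazolidin-2-one | CC(C)(C)C(=O)OCC[C@@H](C)CC/C=C/C(=O)N1[C@H](c2ccccc2)COC1=O
F4 | step 3 | (4R)-3-[(3S,6S)-8-[(2,2-dimethylpropanoyl)oxy]-6-methyl-3-(prop-1-en-2-yl)octanoyl]-4-phenyl-1,3-oxazolidin-2-one | CC(C)(C)C(=O)OCC[C@@H](C)CC[C@H](C(C)=C)CC(=O)N1[C@H](c2ccccc2)COC1=O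
F5 | step 7 | 1-pyrazoline from cis addition of diazomethane across C5=C10 of 12 (CH2 on C10 anti to the side chain, N on C5) | CC(C)(C)C(=O)OCC[C@@H](C)CC[C@H]1C(C(=O)OC)CC(=O)[C@@H]2N=NC[C@]12C
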